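The plan cuts the C4–C4a bond of the lower pyran, ring F (O1, C2, C3, C4, C4a, C8a). The precursor is an open aryl ether. Phloroglucinol ring D already carries the catechin-derived flavan (rings A, B, C) at C8 and, on O1, a threo 1-aryl-2,3-epoxypropyl chain. One Lewis-acid 6-endo epoxide–arene alkylation closes ring F, unmasks the 3-OH for galloylation, and turns the preset threo array into the 2,3-cis relation. It exploits the substitution of ring D. Of the two carbons ortho to O1, C8 is blocked, so only C4a, activated by O1, 5-O and 7-O, can attack. The 4→8 connectivity follows without any regiochemical choice.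

Key step: step 9

Labels: the upper flavan unit has rings A (phloroglucinol), B (catechol) and C (pyran). The lower unit has rings D (phloroglucinol), E (pyrogallol) and F (pyran). The galloyl group is ring G. Each unit is numbered as a flavan (O1, C2, C3, C4, C4a, C5 to C8, C8a). Bn = benzyl.

Assumption: the temporary C4 centre of 3, 4 and 5 is drawn as the epimer expected from attack opposite the 2-aryl group; step 5 erases it, so its configuration has no bearing on the route.

Step 1
Reactants: 1 (+)-catechin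
Product: 2 5,7,3',4'-tetra-O-benzyl-(+)-catechin
Conditions: BnBr (4.4 equiv), K2CO3, DMF, 0 °C to rt
Reagents that add atoms: benzyl bromide, BrCc1ccccc1
Why: Williamson ether synthesis in which carbonate deprotonates only the four phenols, so the secondary 3-OH stays free and neither stereocentre is touched.

Step 2
Reactants: 2 5,7,3',4'-tetra-O-benzyl-(+)-catechin
Product: 3 (2R,3S,4S)-5,7,3',4'-tetrabenzyloxy-4-(2-ethoxyethoxy)flavan-3-ol
Conditions: DDQ (1.5 equiv), HOCH2CH2OEt (5 equiv), CH2Cl2, rt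
Reagents that add atoms: 2-ethoxyethanol, CCOCCO
Why: DDQ benzylic C–H oxidation, in which hydride abstraction from C4 gives a cation stabilised by O1, 5-O and 7-O of ring A, and the alcohol traps it pseudo-axially on the face opposite the 2-aryl group, which sets the temporary C4 centre.

Step 3
Reactants: 3 (2R,3S,4S)-5,7,3',4'-tetrabenzyloxy-4-(2-ethoxyethoxy)flavan-3-ol
Product: 4 O-[(2R,3S,4S)-5,7,3',4'-tetrabenzyloxy-4-(2-ethoxyethoxy)flavan-3-yl] 1H-imidazole-1-carbothioate
Conditions: 1,1'-thiocarbonyldiimidazole, DMAP (10 mol %), toluene, 80 °C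
Reagents that add atoms: 1,1'-thiocarbonyldiimidazole, S=C(n1ccnc1)n1ccnc1
Why: O-thioacylation of the secondary alcohol gives the radical precursor for a Barton–McCombie deoxygenation under neutral conditions that spare the acid-labile 4-alkoxy group and all three stereocentres.

Step 4
Reactants: 4 O-[(2R,3S,4S)-5,7,3',4'-tetrabenzyloxy-4-(2-ethoxyethoxy)flavan-3-yl] 1H-imidazole-1-carbothioate
Product: 5 (2S,4R)-5,7,3',4'-tetrabenzyloxy-4-(2-ethoxyethoxy)flavan
Conditions: Bu3SnH (3 equiv), Et3B (20 mol %), air, toluene, rt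
Reagents that add atoms: none
Why: Barton–McCombie deoxygenation, run at room temperature with ample stannane so that hydrogen transfer to the C3 radical outruns β-scission of the C2–O1 bond, with C2 keeping its geometry and becoming S only through the change in CIP priorities.

Step 5
Reactants: 5 (2S,4R)-5,7,3',4'-tetrabenzyloxy-4-(2-ethoxyethoxy)flavan; 6 3,5-bis(benzyloxy)phenol (3 equiv)
Product: 7 3,5-bis(benzyloxy)-2-[(2S)-2,4-trans-5,7,3',4'-tetrabenzyloxyflavan-4-yl]phenol
Conditions: TMSOTf (0.2 equiv), CH2Cl2, −78 to −40 °C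
Reagents that add atoms: none
Why: Lewis-acid Friedel–Crafts alkylation through the flavan-4-yl cation, in which pseudo-axial attack on the half-chair cation with its equatorial 2-aryl group (also the arrangement that avoids strain against 5-OBn) sets the 2,4-trans C4 centre, and the bulky cation should choose the carbon flanked by the small OH over the one between two OBn groups.

Step 6
Reactants: 8 3,4,5-tris(benzyloxy)benzaldehyde
Product: 9 rac-1-[3,4,5-tris(benzyloxy)phenyl]prop-2-en-1-ol
Conditions: CH2=CHMgBr, THF, 0 °C; then H2O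
Reagents that add atoms: vinylmagnesium bromide, C=C[Mg]Br
Why: Grignard 1,2-addition to a non-enolisable aldehyde gives the racemic allylic alcohol, whose stereocentre is sorted in the next step.

Step 7
Reactants: 9 rac-1-[3,4,5-tris(benzyloxy)phenyl]prop-2-en-1-ol
Product: 10 (S)-[(R)-oxiran-2-yl][3,4,5-tris(benzyloxy)phenyl]methanol (erythro)
Conditions: Ti(OiPr)4 (15 mol %), L-(+)-diisopropyl tartrate (18 mol %), t-BuOOH (0.45 equiv), 4 Å MS, CH2Cl2, −20 °C
Reagents that add atoms: tert-butyl hydroperoxide, CC(C)(C)OO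
Why: Sharpless kinetic resolution, in which the L-(+)-tartrate catalyst epoxidises the (R)-alcohol much faster than the (S)-alcohol and on the face it dictates, giving the erythro (1S,2R) epoxy alcohol and thereby the future C3, while the slow (S)-enantiomer stays unreacted and is separated.

Step 8
Reactants: 7 3,5-bis(benzyloxy)-2-[(2S)-2,4-trans-5,7,3',4'-tetrabenzyloxyflavan-4-yl]phenol; 10 (S)-[(R)-oxiran-2-yl][3,4,5-tris(benzyloxy)phenyl]methanol
Product: 11 (R)-2-{(R)-[3,5-bis(benzyloxy)-2-((2S)-2,4-trans-5,7,3',4'-tetrabenzyloxyflavan-4-yl)phenoxy][3,4,5-tris(benzyloxy)phenyl]methyl}oxirane (threo)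
Conditions: PPh3, DIAD, toluene, 0 °C to rt
Reagents that add atoms: none
Why: Mitsunobu etherification, in which phenol 7 displaces the oxyphosphonium group by SN2 with inversion, turning the (S)-carbinol into the (R)-configured future C2 and erythro into threo, with ionisation held back by the adjacent electron-withdrawing oxirane.

Step 9
Reactants: 11 (R)-2-{(R)-[3,5-bis(benzyloxy)-2-((2S)-2,4-trans-5,7,3',4'-tetrabenzyloxyflavan-4-yl)phenoxy][3,4,5-tris(benzyloxy)phenyl]methyl}oxirane
Product: 12 nona-O-benzyl-(2S)-luteoliflavan-(4β→8)-(−)-epigallocatechin (lower unit 2R,3R, 2,3-cis, free 3-OH)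
Conditions: AuCl3 (5 mol %), AgOTf (15 mol %), 4 Å MS, ClCH2CH2Cl, 0 °C to rt
Reagents that add atoms: none
Why: AuCl3 and AgOTf give a cationic trivalent-gold Lewis acid that binds the oxirane oxygen, C4a of ring D attacks the terminal carbon C4 in an SN2-like way, and proton loss from the Wheland intermediate followed by protodemetalation of the C3 alkoxide gives 12. The reaction type is the known gold-catalysed intramolecular Friedel–Crafts cycloalkylation of aryl 2,3-epoxypropyl ethers to 3-chromanols, including 1-aryl-substituted ethers that give 2-aryl-3-chromanols. Ring F closes in the 6-endo-tet mode, with both oxirane carbons ending inside the ring. No new stereocentre is formed, because the C3–O and C2–O1 bonds are not broken, so the threo (2R,3R) array fixed in steps 7 and 8 becomes the 2,3-cis relation. Site selectivity on ring D is secured by the substrate, since C8 carries the flavan-4-yl group and C6 cannot reach the oxirane, while C4a is activated by O1 and 5-O (ortho) and 7-O (para). The step needs 6-endo over 5-exo attack and alkylation faster than ionisation of the benzylic C2–O1 bond or of the interflavan bond, which is served by the unhindered primary terminus, the strain of the 5-exo transition state, the low catalyst loading at or below room temperature and sieves against adventitious acid.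

Step 10
Reactants: 12 nona-O-benzyl-(2S)-luteoliflavan-(4β→8)-(−)-epigallocatechin; 13 3,4,5-tris(benzyloxy)benzoic acid
Product: 14 dodeca-O-benzyl-(2S)-luteoliflavan-(4β→8)-(−)-epigallocatechin 3-O-gallate
Conditions: DCC, DMAP, CH2Cl2, rt
Reagents that add atoms: none
Why: Steglich esterification acylates the only free hydroxyl, the axial 3-OH of ring F, at oxygen, so C3 keeps its configuration.

Step 11
Reactants: 14 dodeca-O-benzyl-(2S)-luteoliflavan-(4β→8)-(−)-epigallocatechin 3-O-gallate
Product: 15 (2S)-luteoliflavan-(4β→8)-(−)-epigallocatechin 3-O-gallate (CNP0190017.1)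
Conditions: H2 (1 atm), Pd(OH)2/C, THF–MeOH, rt
Reagents that add atoms: none
Why: Catalytic hydrogenolysis should cleave all twelve benzyl ethers under neutral conditions that leave the gallate ester, the two pyran C2–O1 bonds, the interflavan bond and the four stereocentres untouched.

Compound list
1 | (+)-catechin, (2R,3S) | O[C@H]1Cc2c(O)cc(O)cc2O[C@@H]1c1ccc(O)c(O)c1 | starting material
2 | 5,7,3',4'-tetra-O-benzyl-(+)-catechin | O[C@H]1Cc2c(OCc3ccccc3)cc(OCc3ccccc3)cc2O[C@@H]1c1ccc(OCc2ccccc2)c(OCc2ccccc2)c1 | intermediate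
3 | (2R,3S,4S)-5,7,3',4'-tetrabenzyloxy-4-(2-ethoxyethoxy)flavan-3-ol | O[C@H]1[C@@H](OCCOCC)c2c(OCc3ccccc3)cc(OCc3ccccc3)cc2O[C@@H]1c1ccc(OCc2ccccc2)c(OCc2ccccc2)c1 | intermediate
4 | O-[(2R,3S,4S)-5,7,3',4'-tetrabenzyloxy-4-(2-ethoxyethoxy)flavan-3-yl] 1H-imidazole-1-carbothioate | S=C(O[C@H]1[C@@H](OCCOCC)c2c(OCc3ccccc3)cc(OCc3ccccc3)cc2O[C@@H]1c1ccc(OCc2ccccc2)c(OCc2ccccc2)c1)n1ccnc1 | intermediate
5 | (2S,4R)-5,7,3',4'-tetrabenzyloxy-4-(2-ethoxyethoxy)flavan | CCOCCO[C@@H]1C[C@@H](c2ccc(OCc3ccccc3)c(OCc3ccccc3)c2)Oc2cc(OCc3ccccc3)cc(OCc3ccccc3)c21 | intermediate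
6 | 3,5-bis(benzyloxy)phenol | Oc1cc(OCc2ccccc2)cc(OCc2ccccc2)c1 | starting material
7 | 3,5-bis(benzyloxy)-2-[(2S)-2,4-trans-5,7,3',4'-tetrabenzyloxyflavan-4-yl]phenol | Oc1cc(OCc2ccccc2)cc(OCc2ccccc2)c1[C@@H]1C[C@@H](c2ccc(OCc3ccccc3)c(OCc3ccccc3)c2)Oc2cc(OCc3ccccc3)cc(OCc3ccccc3)c21 | intermediate
8 | 3,4,5-tris(benzyloxy)benzaldehyde | O=Cc1cc(OCc2ccccc2)c(OCc2ccccc2)c(OCc2ccccc2)c1 | starting material
9 | rac-1-[3,4,5-tris(benzyloxy)phenyl]prop-2-en-1-ol (racemic) | C=CC(O)c1cc(OCc2ccccc2)c(OCc2ccccc2)c(OCc2ccccc2)c1 | intermediate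
10 | (S)-[(R)-oxiran-2-yl][3,4,5-tris(benzyloxy)phenyl]methanol (erythro) | O[C@H]([C@H]1CO1)c1cc(OCc2ccccc2)c(OCc2ccccc2)c(OCc2ccccc2)c1 | intermediate
11 | (R)-2-{(R)-[3,5-bis(benzyloxy)-2-((2S)-2,4-trans-5,7,3',4'-tetrabenzyloxyflavan-4-yl)phenoxy][3,4,5-tris(benzyloxy)phenyl]methyl}oxirane (threo) | O(c1cc(OCc2ccccc2)cc(OCc2ccccc2)c1[C@@H]1C[C@@H](c2ccc(OCc3ccccc3)c(OCc3ccccc3)c2)Oc2cc(OCc3ccccc3)cc(OCc3ccccc3)c21)[C@@H]([C@H]1CO1)c1cc(OCc2ccccc2)c(OCc2ccccc2)c(OCc2ccccc2)c1 | intermediate
12 | nona-O-benzyl-(2S)-luteoliflavan-(4β→8)-(−)-epigallocatechin (lower unit 2R,3R, free 3-OH) | O[C@@H]1Cc2c(OCc3ccccc3)cc(OCc3ccccc3)c([C@@H]3C[C@@H](c4ccc(OCc5ccccc5)c(OCc5ccccc5)c4)Oc4cc(OCc5ccccc5)cc(OCc5ccccc5)c43)c2O[C@@H]1c1cc(OCc2ccccc2)c(OCc2ccccc2)c(OCc2ccccc2)c1 | intermediate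
13 | 3,4,5-tris(benzyloxy)benzoic acid | OC(=O)c1cc(OCc2ccccc2)c(OCc2ccccc2)c(OCc2ccccc2)c1 | starting material
14 | dodeca-O-benzyl-(2S)-luteoliflavan-(4β→8)-(−)-epigallocatechin 3-O-gallate | O=C(O[C@@H]1Cc2c(OCc3ccccc3)cc(OCc3ccccc3)c([C@@H]3C[C@@H](c4ccc(OCc5ccccc5)c(OCc5ccccc5)c4)Oc4cc(OCc5ccccc5)cc(OCc5ccccc5)c43)c2O[C@@H]1c1cc(OCc2ccccc2)c(OCc2ccccc2)c(OCc2ccccc2)c1)c1cc(OCc2ccccc2)c(OCc2ccccc2)c(OCc2ccccc2)c1 | intermediate
15 | (2S)-luteoliflavan-(4β→8)-(−)-epigallocatechin 3-O-gallate (CNP0190017.1) | O=C(O[C@@H]1Cc2c(O)cc(O)c([C@@H]3C[C@@H](c4ccc(O)c(O)c4)Oc4cc(O)cc(O)c43)c2O[C@@H]1c1cc(O)c(O)c(O)c1)c1cc(O)c(O)c(O)c1 | target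

Total step count: 11. Longest linear sequence: 9 steps (steps 1 to 5 and 8 to 11).

Steps most likely to fail

Step 9. The Lewis acid may ionise the benzylic C2–O1 ether or the acid-labile interflavan bond. Alternatively, the crowded ring D may attack so slowly that the oxirane rearranges first. The fallback exchanges the order of ring closure and interflavan coupling. It sets out from 6 and 10. Mitsunobu etherification of the unhindered phenol 6 with 10 (PPh3, DIAD) gives the monomeric ether (R)-2-{(R)-[3,5-bis(benzyloxy)phenoxy][3,4,5-tris(benzyloxy)phenyl]methyl}oxirane F1. The AuCl3/AgOTf cycloalkylation, now on a substrate without a diarylmethine link and with two equivalent ortho carbons, gives 5,7,3',4',5'-penta-O-benzyl-(−)-epigallocatechin F2. TMSOTf-promoted Friedel–Crafts coupling of excess F2 with 5 then takes place at C8, the usual site for benzylated flavan-3-ol nucleophiles. This comes back to the route at 12. Ring F remains the last ring closed.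

Step 8. The flavan-4-yl group next to the phenolic OH may shield it from the bulky oxyphosphonium ion, and partial ionisation at the benzylic carbon may erode the inversion. The fallback reverses the order in which the two bonds of ring F are made, so that the hindered C–O bond forms intramolecularly. It sets out from 7 and 10. Friedel–Crafts opening of the terminal oxirane carbon of 10 by the free carbon ortho to the OH of 7 (Sc(OTf)3 10 mol %, CH2Cl2, or (CF3)2CHOH as solvent) gives the erythro diol 3,5-bis(benzyloxy)-2-{(2R,3S)-2,3-dihydroxy-3-[3,4,5-tris(benzyloxy)phenyl]propyl}-6-[(2S)-2,4-trans-5,7,3',4'-tetrabenzyloxyflavan-4-yl]phenol F3. An intramolecular Mitsunobu cyclodehydration (PPh3, DIAD, THF) follows, in which the phenol displaces the activated benzylic hydroxyl with inversion in the 6-exo-tet mode. This turns erythro into 2,3-cis and comes back to the route at 12.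

Step 5. The cation may attack the carbon between the two benzyloxy groups, the facial selectivity at C4 may be poor, or the electrophile may condense with itself. The fallback moves the regiochemical decision from C–C to C–O bond formation. It sets out from 5, which is coupled with an excess of C3-symmetric phloroglucinol (BF3·OEt2, 1,4-dioxane–CH2Cl2, rt). All three ring carbons are equivalent, and reversible ionisation lets the 2,4-trans epimer accumulate. The product is 2-[(2S)-2,4-trans-5,7,3',4'-tetrabenzyloxyflavan-4-yl]benzene-1,3,5-triol F4. Controlled benzylation (BnBr 2 equiv, K2CO3, DMF) should take the unhindered para OH and one of the two equivalent ortho OH groups. This comes back to the route at 7.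

Further compounds
F1 | step 9 | (R)-2-{(R)-[3,5-bis(benzyloxy)phenoxy][3,4,5-tris(benzyloxy)phenyl]methyl}oxirane | O(c1cc(OCc2ccccc2)cc(OCc2ccccc2)c1)[C@@H]([C@H]1CO1)c1cc(OCc2ccccc2)c(OCc2ccccc2)c(OCc2ccccc2)c1
F2 | step 9 | 5,7,3',4',5'-penta-O-benzyl-(−)-epigallocatechin | O[C@@H]1Cc2c(OCc3ccccc3)cc(OCc3ccccc3)cc2O[C@@H]1c1cc(OCc2ccccc2)c(OCc2ccccc2)c(OCc2ccccc2)c1
F3 | step 8 | 3,5-bis(benzyloxy)-2-{(2R,3S)-2,3-dihydroxy-3-[3,4,5-tris(benzyloxy)phenyl]propyl}-6-[(2S)-2,4-trans-5,7,3',4'-tetrabenzyloxyflavan-4-yl]phenol | O[C@H](Cc1c(OCc2ccccc2)cc(OCc2ccccc2)c([C@@H]2C[C@@H](c3ccc(OCc4ccccc4)c(OCc4ccccc4)c3)Oc3cc(OCc4ccccc4)cc(OCc4ccccc4)c32)c1O)[C@@H](O)c1cc(OCc2ccccc2)c(OCc2ccccc2)c(OCc2ccccc2)c1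
F4 | step 5 | 2-[(2S)-2,4-trans-5,7,3',4'-tetrabenzyloxyflavan-4-yl]benzene-1,3,5-triol | Oc1cc(O)c([C@@H]2C[C@@H](c3ccc(OCc4ccccc4)c(OCc4ccccc4)c3)Oc3cc(OCc4ccccc4)cc(OCc4ccccc4)c32)c(O)c1
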